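**Retrosynthetic overview**

1. Feature: the upper flavan has rings A, C, B and the lower flavan has rings D, F, E. Ring B holds its two carbon substituents on neighbouring atoms (upper C2 on C1', lower C8 on C6'), opposite the C3'/C4' catechol, so C1' and C6' map onto the two equivalent carbons of a 4,5-dioxygenated benzyne.
2. Late disconnections: first the ten O-benzyl groups (hydrogenolysis). Then O1–C8a of ring C, made by palladium-catalysed O-arylation of the C2 hydroxyl with a ring A bromide, which leaves C2 untouched.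
3. Key disconnection: lower C8–C6' and C1'–upper C2 are made in one flask from a C8 aryllithium, the aryne and an (R)-alpha-benzyloxy aldehyde; a magnesium chelate sets C2.
4. Fragments: (−)-epicatechin brings rings D, F, E and both lower stereocentres. Catechol gives the aryne precursor. 5-Bromoresorcinol and a glycolate imide give the aldehyde, with C3 set by auxiliary-controlled alkylation.
5. Ring order: rings A, B, D, E and F are present in the starting materials; ring C is the only ring formed (step 15).

Key step: step 14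

Assumption: the target structure gives no axial descriptor for the C6'–C8 biaryl bond (three ortho substituents, two of them oxygen). The axis is therefore treated as not configurationally fixed, and intermediates may appear as rotamers.

**Step 1**
Reactants: 1 (−)-epicatechin
Product: 2 5,7,3',4'-tetra-O-benzyl-(−)-epicatechin
Conditions: BnBr (4.2 equiv), K2CO3, DMF, 0 °C → rt, Ar
Reagents that add atoms: benzyl bromide, BrCc1ccccc1
Why: Williamson ether synthesis, in which carbonate deprotonates only the four phenols and not the C3 alcohol, and the mild base at low temperature should avoid ring-opening epimerisation at C2.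

**Step 2**
Reactants: 2 5,7,3',4'-tetra-O-benzyl-(−)-epicatechin
Product: 3 8-bromo-5,7,3',4'-tetra-O-benzyl-(−)-epicatechin
Conditions: NBS (1.0 equiv), CH2Cl2, −78 °C → rt, dark
Reagents that add atoms: N-bromosuccinimide, O=C1CCC(=O)N1Br
Why: Electrophilic aromatic bromination, in which the phloroglucinol-type ring D is the most electron-rich ring and C8, next to the tied-back pyran oxygen, is less shielded than C6 between two benzyloxy groups, the site preference established for benzylated flavan-3-ols.

**Step 3**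
Reactants: 3 8-bromo-5,7,3',4'-tetra-O-benzyl-(−)-epicatechin
Product: 5 8-bromo-3,5,7,3',4'-penta-O-benzyl-(−)-epicatechin, via sodium C3 alkoxide 4 (not isolated)
Conditions: NaH, DMF, 0 °C; BnBr, 0 °C → rt
Reagents that add atoms: benzyl bromide, BrCc1ccccc1
Why: Williamson ether synthesis on the secondary alkoxide, and with all phenols capped no quinone methide pathway is open, so C2 and C3 keep their configuration.

**Step 4**
Reactants: 6 catechol
Product: 7 4,5-dibromocatechol
Conditions: Br2 (2.0 equiv), AcOH, 0 °C → rt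
Reagents that add atoms: bromine, BrBr
Why: Electrophilic aromatic bromination in which each bromine enters para to one hydroxyl group, which leads to the 4,5-dibromide.

**Step 5**
Reactants: 7 4,5-dibromocatechol
Product: 8 1,2-dibromo-4,5-bis(benzyloxy)benzene
Conditions: BnBr (2.2 equiv), K2CO3, acetone, reflux
Reagents that add atoms: benzyl bromide, BrCc1ccccc1
Why: Williamson ether synthesis on two acidic phenols, and brominating before benzylating keeps the benzyl ethers away from HBr.

**Step 6**
Reactants: 9 5-bromoresorcinol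
Product: 10 1-bromo-3,5-bis(benzyloxy)benzene
Conditions: BnBr (2.2 equiv), K2CO3, acetone, reflux
Reagents that add atoms: benzyl bromide, BrCc1ccccc1
Why: Williamson ether synthesis, in which the aryl bromide is inert.

**Step 7**
Reactants: 10 1-bromo-3,5-bis(benzyloxy)benzene
Product: 12 2-bromo-4,6-bis(benzyloxy)benzaldehyde, via aryl iminium chloride 11 (not isolated)
Conditions: POCl3, DMF, 0 → 70 °C; then ice-water
Reagents that add atoms: N,N-dimethylformamide, CN(C)C=O; water, O
Why: Vilsmeier–Haack formylation, in which the bulky chloroiminium ion attacks one of the two equivalent positions para to one benzyloxy group and ortho to the other instead of the site between both benzyloxy groups, as is known for 1-bromo-3,5-dialkoxybenzenes.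

**Step 8**
Reactants: 12 2-bromo-4,6-bis(benzyloxy)benzaldehyde
Product: 13 [2-bromo-4,6-bis(benzyloxy)phenyl]methanol
Conditions: NaBH4, THF/MeOH, 0 °C
Reagents that add atoms: none
Why: Borohydride reduction of an aryl aldehyde, which leaves the aryl bromide and the benzyl ethers untouched.

**Step 9**
Reactants: 13 [2-bromo-4,6-bis(benzyloxy)phenyl]methanol
Product: 14 1-bromo-2-(bromomethyl)-3,5-bis(benzyloxy)benzene
Conditions: PBr3 (0.4 equiv), Et2O, 0 °C; used at once without chromatography
Reagents that add atoms: phosphorus tribromide, BrP(Br)Br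
Why: Substitution of an activated benzylic alcohol through its phosphite ester, which is fast at 0 °C because the ortho and para oxygen donors stabilise the developing benzylic cation character.

**Step 10**
Reactants: 15 (S)-4-benzyloxazolidin-2-one; 16 benzyloxyacetyl chloride
Product: 18 (S)-4-benzyl-3-(benzyloxyacetyl)oxazolidin-2-one, via N-lithio oxazolidinone 17 (not isolated)
Conditions: n-BuLi, THF, −78 °C; 16, −78 → 0 °C
Reagents that add atoms: none
Why: N-acylation of the lithiated Evans auxiliary with an acid chloride, and working without an amine base avoids ketene formation from the alkoxyacetyl chloride.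

**Step 11**
Reactants: 18 (S)-4-benzyl-3-(benzyloxyacetyl)oxazolidin-2-one; 14 1-bromo-2-(bromomethyl)-3,5-bis(benzyloxy)benzene
Product: 20 (S)-4-benzyl-3-{(R)-2-benzyloxy-3-[2-bromo-4,6-bis(benzyloxy)phenyl]propanoyl}oxazolidin-2-one, via sodium Z-enolate 19 (not isolated)
Conditions: NaN(SiMe3)2, THF, −78 °C; 14, −78 → −40 °C
Reagents that add atoms: none
Why: Evans-type asymmetric glycolate alkylation, in which the chelated sodium Z-enolate is attacked by the reactive benzylic bromide on the face opposite the C4 benzyl group of the (S)-auxiliary, which sets the future upper C3 as (R).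

**Step 12**
Reactants: 20 (S)-4-benzyl-3-{(R)-2-benzyloxy-3-[2-bromo-4,6-bis(benzyloxy)phenyl]propanoyl}oxazolidin-2-one
Product: 21 (R)-2-benzyloxy-3-[2-bromo-4,6-bis(benzyloxy)phenyl]propan-1-ol
Conditions: LiBH4, MeOH (1 equiv), THF, 0 °C
Reagents that add atoms: none
Why: Reductive cleavage of an N-acyloxazolidinone, in which LiBH4 attacks the exocyclic carbonyl and gives the primary alcohol without touching the stereocentre, the aryl bromide or the benzyl ethers.

**Step 13**
Reactants: 21 (R)-2-benzyloxy-3-[2-bromo-4,6-bis(benzyloxy)phenyl]propan-1-ol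
Product: 22 (R)-2-benzyloxy-3-[2-bromo-4,6-bis(benzyloxy)phenyl]propanal
Conditions: Dess–Martin periodinane, CH2Cl2, 0 °C → rt; used crude on the same day
Reagents that add atoms: none
Why: Dess–Martin oxidation runs without base, so the alpha-alkoxy aldehyde should form without enolisation at the stereocentre.

**Step 14**
Reactants: 5 8-bromo-3,5,7,3',4'-penta-O-benzyl-(−)-epicatechin; 8 1,2-dibromo-4,5-bis(benzyloxy)benzene; 22 (R)-2-benzyloxy-3-[2-bromo-4,6-bis(benzyloxy)phenyl]propanal
Product: 28 (1R,2R)-2-benzyloxy-3-[2-bromo-4,6-bis(benzyloxy)phenyl]-1-{4,5-bis(benzyloxy)-2-[penta-O-benzyl-(−)-epicatechin-8-yl]phenyl}propan-1-ol (syn carbinol; upper C2 R and C3 R), via C8 aryllithium 23 (not isolated), via dibenzyloxybenzyne 24 (not isolated), via 2-lithiobiaryl 25 (not isolated), via 2-bromobiaryl 26 (not isolated), via biaryl Grignard reagent 27 (not isolated)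
Conditions: 5 (1.3 equiv), n-BuLi (1.3 equiv), THF, −78 °C; 8 (1.2 equiv) in THF, slow addition, −78 °C; n-BuLi (1.2 equiv), −78 °C; MgBr2·OEt2, −78 → −40 °C; cannulated into 22 (1.0 equiv) + MgBr2·OEt2, CH2Cl2, −78 → −20 °C; aq NH4Cl
Reagents that add atoms: none
Why: Bromine–lithium exchange converts 5 into the C8 aryllithium 23, which starts a halogen-transfer chain with 8: exchange at one C–Br bond and loss of LiBr release aryne 24, 23 adds to it (bond lower C8–C6') to give 25, and 25 abstracts bromine from the next molecule of 8, so the adduct rests as bromide 26 until the second charge of n-BuLi regenerates 25. MgBr2·OEt2 then turns 25 into the less basic Grignard reagent 27, which adds to the aldehyde carbon of 22 (bond C1'–upper C2) much faster than it could exchange with the ring A bromide. The closest known reaction types are the aryne coupling of 2,6-dialkoxyaryllithiums with 1,2-dihaloarenes followed by electrophilic trapping of the 2-metallobiaryl, and the Cram-chelate addition of aryl Grignard reagents to alpha-alkoxy aldehydes. The step closes no ring. The one new stereocentre, upper C2, should be set as (R) by the five-membered chelate of magnesium with the aldehyde oxygen and the C3 benzyloxy oxygen, in which the aryl group enters from the face of the C3 hydrogen and away from the CH2Ar arm, giving the syn (2R,3R) relation. Site selectivity on the aryne is not needed because its two reactive carbons are equivalent, and chemoselectivity among the organometallics is secured by slow addition of 8 at −78 °C, n-BuLi matched to 8, full lithium-to-magnesium exchange before 22 enters, and pre-complexation of 22 in CH2Cl2 to offset the THF.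

**Step 15**
Reactants: 28 syn (1R,2R) carbinol
Product: 29 deca-O-benzyl derivative of the target (ring C closed; upper 2R,3R and lower 2R,3R)
Conditions: Pd(OAc)2 (cat.), 2-(di-tert-butylphosphino)-1,1'-binaphthyl (cat.), Cs2CO3, toluene, 70–80 °C
Reagents that add atoms: none
Why: Buchwald–Hartwig-type intramolecular C–O coupling, in which zerovalent palladium inserts into the only C–Br bond (ring A C8a), the C2 alkoxide binds, and the bulky electron-rich phosphine favours six-membered-ring C–O reductive elimination over beta-hydride elimination, while the C2–O bond is never broken, so the (R) configuration and the 2,3-cis relation are retained.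

**Step 16**
Reactants: 29 deca-O-benzyl derivative of the target
Product: 30 target CNP0353739.3
Conditions: H2 (1 atm), Pd(OH)2 on carbon, THF/MeOH/H2O, rt; filtration and freeze-drying under Ar
Reagents that add atoms: none
Why: Catalytic hydrogenolysis cleaves all ten O-benzyl groups under mild conditions, under which the cyclic C2–O1 bonds of flavans, the biaryl bond and the four stereocentres are known to persist.

**Compound list**

1 | (−)-epicatechin, (2R,3R) | Oc1cc(O)c2c(c1)O[C@H](c1ccc(O)c(O)c1)[C@H](O)C2 | starting material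
2 | 5,7,3',4'-tetra-O-benzyl-(−)-epicatechin | O(Cc4ccccc4)c1cc(OCc4ccccc4)c2c(c1)O[C@H](c1ccc(OCc4ccccc4)c(OCc4ccccc4)c1)[C@H](O)C2 | intermediate
3 | 8-bromo-5,7,3',4'-tetra-O-benzyl-(−)-epicatechin | Brc1c(OCc4ccccc4)cc(OCc4ccccc4)c3c1O[C@H](c1ccc(OCc4ccccc4)c(OCc4ccccc4)c1)[C@H](O)C3 | intermediate
4 | sodium C3 alkoxide of 3 | Brc1c(OCc4ccccc4)cc(OCc4ccccc4)c3c1O[C@H](c1ccc(OCc4ccccc4)c(OCc4ccccc4)c1)[C@H]([O-])C3.[Na+] | intermediate
5 | 8-bromo-3,5,7,3',4'-penta-O-benzyl-(−)-epicatechin | Brc1c(OCc4ccccc4)cc(OCc4ccccc4)c3c1O[C@H](c1ccc(OCc4ccccc4)c(OCc4ccccc4)c1)[C@H](OCc4ccccc4)C3 | intermediate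
6 | catechol | Oc1ccccc1O | starting material
7 | 4,5-dibromocatechol | Oc1cc(Br)c(Br)cc1O | intermediate
8 | 1,2-dibromo-4,5-bis(benzyloxy)benzene | Brc1cc(OCc4ccccc4)c(OCc4ccccc4)cc1Br | intermediate
9 | 5-bromoresorcinol | Oc1cc(O)cc(Br)c1 | starting material
10 | 1-bromo-3,5-bis(benzyloxy)benzene | Brc1cc(OCc2ccccc2)cc(OCc2ccccc2)c1 | intermediate
11 | N-[2-bromo-4,6-bis(benzyloxy)benzylidene]-N-methylmethanaminium chloride | C[N+](C)=Cc1c(Br)cc(OCc2ccccc2)cc1OCc1ccccc1.[Cl-] | intermediate
12 | 2-bromo-4,6-bis(benzyloxy)benzaldehyde | O=Cc1c(Br)cc(OCc2ccccc2)cc1OCc1ccccc1 | intermediate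
13 | [2-bromo-4,6-bis(benzyloxy)phenyl]methanol | OCc1c(Br)cc(OCc2ccccc2)cc1OCc1ccccc1 | intermediate
14 | 1-bromo-2-(bromomethyl)-3,5-bis(benzyloxy)benzene | BrCc1c(Br)cc(OCc2ccccc2)cc1OCc1ccccc1 | intermediate
15 | (S)-4-benzyloxazolidin-2-one | O=C1OC[C@H](Cc2ccccc2)N1 | starting material
16 | benzyloxyacetyl chloride | O=C(Cl)COCc1ccccc1 | starting material
17 | N-lithio-(S)-4-benzyloxazolidin-2-one | O=C1OC[C@H](Cc2ccccc2)N1[Li] | intermediate
18 | (S)-4-benzyl-3-(benzyloxyacetyl)oxazolidin-2-one | O=C1OC[C@H](Cc2ccccc2)N1C(=O)COCc1ccccc1 | intermediate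
19 | sodium (Z)-enolate of 18 | O=C1OC[C@H](Cc2ccccc2)N1/C([O-])=C/OCc1ccccc1.[Na+] | intermediate
20 | (S)-4-benzyl-3-{(R)-2-benzyloxy-3-[2-bromo-4,6-bis(benzyloxy)phenyl]propanoyl}oxazolidin-2-one | O=C1OC[C@H](Cc2ccccc2)N1C(=O)[C@H](OCc1ccccc1)Cc1c(Br)cc(OCc2ccccc2)cc1OCc1ccccc1 | intermediate
21 | (R)-2-benzyloxy-3-[2-bromo-4,6-bis(benzyloxy)phenyl]propan-1-ol | OC[C@H](OCc1ccccc1)Cc1c(Br)cc(OCc2ccccc2)cc1OCc1ccccc1 | intermediate
22 | (R)-2-benzyloxy-3-[2-bromo-4,6-bis(benzyloxy)phenyl]propanal | O=C[C@H](OCc4ccccc4)Cc1c(Br)cc(OCc4ccccc4)cc1OCc4ccccc4 | intermediate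
23 | 8-lithio-3,5,7,3',4'-penta-O-benzyl-(−)-epicatechin | [Li]c1c(OCc4ccccc4)cc(OCc4ccccc4)c3c1O[C@H](c1ccc(OCc4ccccc4)c(OCc4ccccc4)c1)[C@H](OCc4ccccc4)C3 | intermediate
24 | 4,5-bis(benzyloxy)benzyne | C1#CC=C(OCc2ccccc2)C(OCc2ccccc2)=C1 | intermediate
25 | 8-[2-lithio-4,5-bis(benzyloxy)phenyl]-penta-O-benzyl-(−)-epicatechin | [Li]c1cc(OCc4ccccc4)c(OCc4ccccc4)cc1-c1c(OCc4ccccc4)cc(OCc4ccccc4)c3c1O[C@H](c1ccc(OCc4ccccc4)c(OCc4ccccc4)c1)[C@H](OCc4ccccc4)C3 | intermediate
26 | 8-[2-bromo-4,5-bis(benzyloxy)phenyl]-penta-O-benzyl-(−)-epicatechin | Brc1cc(OCc4ccccc4)c(OCc4ccccc4)cc1-c1c(OCc4ccccc4)cc(OCc4ccccc4)c3c1O[C@H](c1ccc(OCc4ccccc4)c(OCc4ccccc4)c1)[C@H](OCc4ccccc4)C3 | intermediate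
27 | 8-[2-(bromomagnesio)-4,5-bis(benzyloxy)phenyl]-penta-O-benzyl-(−)-epicatechin | Br[Mg]c1cc(OCc4ccccc4)c(OCc4ccccc4)cc1-c1c(OCc4ccccc4)cc(OCc4ccccc4)c3c1O[C@H](c1ccc(OCc4ccccc4)c(OCc4ccccc4)c1)[C@H](OCc4ccccc4)C3 | intermediate
28 | open-chain syn (1R,2R) carbinol (upper C2 R, C3 R) with the full carbon skeleton | O[C@H](c1cc(OCc4ccccc4)c(OCc4ccccc4)cc1-c1c(OCc4ccccc4)cc(OCc4ccccc4)c3c1O[C@H](c1ccc(OCc4ccccc4)c(OCc4ccccc4)c1)[C@H](OCc4ccccc4)C3)[C@H](OCc4ccccc4)Cc1c(Br)cc(OCc4ccccc4)cc1OCc4ccccc4 | intermediate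
29 | deca-O-benzyl derivative of the target | O(Cc4ccccc4)c1cc(OCc4ccccc4)c2c(c1)O[C@H](c1cc(OCc4ccccc4)c(OCc4ccccc4)cc1-c1c(OCc4ccccc4)cc(OCc4ccccc4)c3c1O[C@H](c1ccc(OCc4ccccc4)c(OCc4ccccc4)c1)[C@H](OCc4ccccc4)C3)[C@H](OCc4ccccc4)C2 | intermediate
30 | CNP0353739.3, 6'-(epicatechin-8-yl)epicatechin, all four centres R | Oc1cc(O)c2c(c1)O[C@H](c1cc(O)c(O)cc1-c1c(O)cc(O)c3c1O[C@H](c1ccc(O)c(O)c1)[C@H](O)C3)[C@H](O)C2 | target

**Step count**

- Total step count: 16.
- Longest linear sequence: 10 steps from 5-bromoresorcinol (steps 6, 7, 8, 9, 11, 12, 13, 14, 15, 16).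

**Steps most likely to fail**

**1. Step 14.**

What may go wrong:
- The organometallic species may interfere with each other in the single flask. Possible pathways are aryne oligomerisation, renewed lithiation of 5 regenerated in chain initiation, and proton transfer from a benzylic CH2 to the aryl anion.
- The residual THF may erode chelate control, giving poor facial selectivity at C2.
- The hindered Grignard reagent may enolise the aldehyde.

The fallback sets out from 26 and 20 and comes back at 28. The relay is cut after its first half: the aryne coupling of 23 with 8 is quenched with methanol and 26 is purified. Imide 20 is treated with MeNH(OMe)·HCl and AlMe3 in CH2Cl2 to give the Weinreb amide (R)-2-benzyloxy-3-[2-bromo-4,6-bis(benzyloxy)phenyl]-N-methoxy-N-methylpropanamide F1. Pure 26 is lithiated with n-BuLi at −78 °C, moved to magnesium as 27, and acylated with F1 at 0 °C to give the aryl ketone F2. The C2 stereocentre then comes from hydride delivery instead of aryl delivery. KBH(s-Bu)3 in THF at −78 °C has no chelating counter-ion and should follow the polar Felkin–Anh model. In that model the C3–O bond lies anti to the incoming hydride, which leads to the syn carbinol 28.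

**2. Step 15.**

What may go wrong:
- Beta-hydride elimination from the palladium alkoxide at the C2–H bond may compete, oxidising the carbinol and reducing the ring A bromide.
- The C–O reductive elimination may be slow next to the crowded biaryl.

The fallback sets out from 28 and comes back at 29. It reverses the polarity of the ring closure: the ring A oxygen becomes the nucleophile and C2 the electrophile. The sequence is as follows.
- Dess–Martin oxidation of 28 gives the aryl ketone F2.
- Zn(BH4)2 in Et2O at −30 °C reduces F2 through the zinc chelate to the anti (1S,2R) carbinol F3.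
- Miyaura borylation (B2pin2, PdCl2(dppf), KOAc, dioxane, 80 °C) gives the pinacol boronate F4.
- NaBO3·4H2O in THF/H2O gives the phenol F5.
- Intramolecular Mitsunobu etherification (PPh3, DIAD, THF, 0 °C) forms O1–C2 with inversion, which converts the (S) carbinol carbon into the (R) centre of 29.

**3. Step 11 (with step 9).**

What may go wrong:
- The electron-rich benzylic bromide may alkylate itself on standing.
- Substitution at the doubly ortho-substituted benzylic carbon may be slower than decomposition of the glycolate enolate.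

The fallback sets out from 10 and comes back at 21. It takes the stereocentre from the chiral pool. The sequence is as follows.
- NIS in MeCN iodinates 10 para to one benzyloxy group to give 1-bromo-2-iodo-3,5-bis(benzyloxy)benzene F6.
- Selective iodine–magnesium exchange (i-PrMgCl, THF, −40 °C) gives 2-bromo-4,6-bis(benzyloxy)phenylmagnesium chloride F7.
- Opening of commercial (R)-trityl glycidyl ether at its terminal carbon, catalysed by CuBr·SMe2, gives the secondary alcohol (R)-1-[2-bromo-4,6-bis(benzyloxy)phenyl]-3-(trityloxy)propan-2-ol F8.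
- NaH and BnBr give the benzyl ether F9.
- TsOH (cat.) in MeOH/CH2Cl2 removes the trityl group to give 21.

**Further compounds**

F1 | step 14 | (R)-2-benzyloxy-3-[2-bromo-4,6-bis(benzyloxy)phenyl]-N-methoxy-N-methylpropanamide | CON(C)C(=O)[C@H](OCc1ccccc1)Cc1c(Br)cc(OCc2ccccc2)cc1OCc1ccccc1
F2 | step 14 | (R)-2-benzyloxy-3-[2-bromo-4,6-bis(benzyloxy)phenyl]-1-{4,5-bis(benzyloxy)-2-[penta-O-benzyl-(−)-epicatechin-8-yl]phenyl}propan-1-one | O=C(c1cc(OCc4ccccc4)c(OCc4ccccc4)cc1-c1c(OCc4ccccc4)cc(OCc4ccccc4)c3c1O[C@H](c1ccc(OCc4ccccc4)c(OCc4ccccc4)c1)[C@H](OCc4ccccc4)C3)[C@H](OCc4ccccc4)Cc1c(Br)cc(OCc4ccccc4)cc1OCc4ccccc4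
F3 | step 15 | anti (1S,2R) carbinol, C2 epimer of 28 | O[C@@H](c1cc(OCc4ccccc4)c(OCc4ccccc4)cc1-c1c(OCc4ccccc4)cc(OCc4ccccc4)c3c1O[C@H](c1ccc(OCc4ccccc4)c(OCc4ccccc4)c1)[C@H](OCc4ccccc4)C3)[C@H](OCc4ccccc4)Cc1c(Br)cc(OCc4ccccc4)cc1OCc4ccccc4
F4 | step 15 | pinacol boronate of F3 (boron in place of the ring A bromine) | O[C@@H](c1cc(OCc4ccccc4)c(OCc4ccccc4)cc1-c1c(OCc4ccccc4)cc(OCc4ccccc4)c3c1O[C@H](c1ccc(OCc4ccccc4)c(OCc4ccccc4)c1)[C@H](OCc4ccccc4)C3)[C@H](OCc4ccccc4)Cc1c(B5OC(C)(C)C(C)(C)O5)cc(OCc4ccccc4)cc1OCc4ccccc4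
F5 | step 15 | ring A phenol of the anti (1S,2R) carbinol | O[C@@H](c1cc(OCc4ccccc4)c(OCc4ccccc4)cc1-c1c(OCc4ccccc4)cc(OCc4ccccc4)c3c1O[C@H](c1ccc(OCc4ccccc4)c(OCc4ccccc4)c1)[C@H](OCc4ccccc4)C3)[C@H](OCc4ccccc4)Cc1c(O)cc(OCc4ccccc4)cc1OCc4ccccc4
F6 | step 11 | 1-bromo-2-iodo-3,5-bis(benzyloxy)benzene | Brc1cc(OCc2ccccc2)cc(OCc2ccccc2)c1I
F7 | step 11 | 2-bromo-4,6-bis(benzyloxy)phenylmagnesium chloride | Cl[Mg]c1c(Br)cc(OCc2ccccc2)cc1OCc1ccccc1
F8 | step 11 | (R)-1-[2-bromo-4,6-bis(benzyloxy)phenyl]-3-(trityloxy)propan-2-ol | C(c1ccccc1)(c1ccccc1)(c1ccccc1)OC[C@H](O)Cc1c(Br)cc(OCc2ccccc2)cc1OCc1ccccc1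
F9 | step 11 | (R)-1-bromo-2-[2-benzyloxy-3-(trityloxy)propyl]-3,5-bis(benzyloxy)benzene | C(c1ccccc1)(c1ccccc1)(c1ccccc1)OC[C@H](OCc1ccccc1)Cc1c(Br)cc(OCc2ccccc2)cc1OCc1ccccc1
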